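**Retrosynthetic overview**

1. Pyranone ring (closed last): the lactone C–O bond and the C3=C4 bond are cut together, leading back to 2-hydroxy-4-methoxybenzaldehyde and a dearomatised bicyclic enol lactone. Acyl transfer from that enol lactone to the phenol also frees the ring ketone next to the CH2.
2. Tertiary carbinol: the C–OH bond is cut by an enantioselective hydroxylative dearomatisation (ortho-quinol formation) of a prenylated homogentisic lactone. The lactone keeps the para oxygen acylated, so the hydroquinone cannot escape to the quinone.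
3. Prenyl group: ortho C-prenylation of homogentisic acid γ-lactone with prenol.
4. Ring order: the carbocycle is the benzene ring of the lactone from the start and becomes the cyclohexenedione in the dearomatisation. The pyranone ring is then closed onto the anisole ring brought by the aldehyde, and the temporary five-membered lactone is opened in that same step.
5. This follows the presumed biosynthesis: prenylation of a homogentisate-type hydroquinone, oxygenative dearomatisation at the prenylated carbon, and lactonisation of an ortho-hydroxycinnamoyl unit.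

Assumption: the facial sense of the chiral iodyl reagent in step 2 cannot be predicted with certainty; the reagent enantiomer that gives the (6R)-product is assigned by the first run.
Assumption: the iodyl reagent is not a catalogue item; it is made beforehand by dimethyldioxirane oxidation of its iodoarene, which is recovered from step 2 and re-oxidised.

**Route**

Step 1
Reactants: 1 5-hydroxy-1-benzofuran-2(3H)-one (homogentisic acid γ-lactone); 2 3-methylbut-2-en-1-ol (prenol)
Product: 3 5-hydroxy-6-(3-methylbut-2-en-1-yl)-1-benzofuran-2(3H)-one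
Conditions: 2 (1.5 equiv), acidic Al2O3 (activated, ca. 2 g per mmol), ClCH2CH2Cl, 80 °C, 16 h
Reagents that add atoms: none
Why: Friedel–Crafts ortho-prenylation templated by the acidic alumina surface: phenol and allylic alcohol are bound side by side, so the allyl cation equivalent is delivered ortho to the free hydroxyl, and C6 (para to the lactone CH2, open on its other side) is preferred over C4 (wedged against the ring fusion), while the absence of base spares the lactone and its acidic C3 methylene; no stereocentre is formed.

Step 2
Reactants: 3 5-hydroxy-6-(3-methylbut-2-en-1-yl)-1-benzofuran-2(3H)-one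
Product: 4 (6R)-6-hydroxy-6-(3-methylbut-2-en-1-yl)-1-benzofuran-2,5(3H,6H)-dione
Conditions: chiral iodyl arene (1.2 equiv, the enantiomer that gives 6R), AcOH (2 equiv), MeOCH2CH2OMe, −40 to −20 °C, dark; then Me2S (3 equiv), −20 °C; cold SiO2 filtration, used at once
Reagents that add atoms: 2-(2-iodylphenyl)-4-(propan-2-yl)-4,5-dihydro-1,3-oxazole (configuration not encoded in the SMILES), CC(C)C1COC(=N1)c1ccccc1I(=O)=O
Why: Hydroxylative phenol dearomatisation by a chiral λ5-iodane: the phenol oxygen binds to pentavalent iodine and an iodine-bound oxygen is transferred within the complex to the alkylated ortho carbon C6 (the pattern known for 2-alkyl-5-substituted phenols, C4 being shielded by the ring fusion), the oxazoline stereocentre beside iodine selecting one face of the flat phenol and thereby setting the new carbinol centre as R, while the para oxygen, tied up as the lactone, cannot give a para-quinone and the prenyl alkene does not react with iodyl arenes.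

Step 3
Reactants: 4 (6R)-6-hydroxy-6-(3-methylbut-2-en-1-yl)-1-benzofuran-2,5(3H,6H)-dione; 5 2-hydroxy-4-methoxybenzaldehyde
Product: 7 3-[(4R)-4-hydroxy-4-(3-methylbut-2-en-1-yl)-3,6-dioxocyclohex-1-en-1-yl]-7-methoxy-2H-chromen-2-one, via aryl ester 6 (not isolated)
Conditions: 5 (1.1 equiv), Et3N (1.2 equiv), 4 Å molecular sieves, MeCN, 0 °C to rt, 6–12 h; pH 5 buffer work-up
Reagents that add atoms: none
Why: Proposed new method: the phenoxide of 5 attacks the enol-lactone carbonyl of 4 (enol esters are irreversible acyl donors because the leaving enol becomes a ketone), which opens the five-membered ring to aryl ester 6 and turns C7a into the ring ketone next to the CH2; the methylene of 6, activated by the ester and vinylogously by the enone, then closes on the neighbouring aldehyde by intramolecular Knoevenagel condensation and loss of water to give the pyranone ring, the closest known reactions being the Et3N-mediated condensation of benzofuran-2(3H)-ones with salicylaldehydes to 3-(2-hydroxyphenyl)coumarins and the base-induced cyclisation of 2-formylphenyl arylacetates; the quaternary carbinol is not touched, so its R configuration is carried into 7.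

**Compound list**

1 | 5-hydroxy-1-benzofuran-2(3H)-one (homogentisic acid γ-lactone) | O=C1Cc2cc(O)ccc2O1 | starting material
2 | 3-methylbut-2-en-1-ol (prenol) | CC(C)=CCO | starting material
3 | 5-hydroxy-6-(3-methylbut-2-en-1-yl)-1-benzofuran-2(3H)-one | O=C1Cc2cc(O)c(CC=C(C)C)cc2O1 | intermediate
4 | (6R)-6-hydroxy-6-(3-methylbut-2-en-1-yl)-1-benzofuran-2,5(3H,6H)-dione | O=C1CC2=CC(=O)[C@@](O)(CC=C(C)C)C=C2O1 | intermediate
5 | 2-hydroxy-4-methoxybenzaldehyde | COc1ccc(C=O)c(O)c1 | starting material
6 | 2-formyl-5-methoxyphenyl 2-[(4R)-4-hydroxy-4-(3-methylbut-2-en-1-yl)-3,6-dioxocyclohex-1-en-1-yl]acetate | COc1ccc(C=O)c(OC(=O)CC2=CC(=O)[C@@](O)(CC=C(C)C)CC2=O)c1 | intermediate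
7 | 3-[(4R)-4-hydroxy-4-(3-methylbut-2-en-1-yl)-3,6-dioxocyclohex-1-en-1-yl]-7-methoxy-2H-chromen-2-one | COc1ccc2cc(C3=CC(=O)[C@@](O)(CC=C(C)C)CC3=O)c(=O)oc2c1 | target

**Step count and risks**

Total step count: 3. Longest linear sequence: 3 steps (1 → 3 → 4 → 7); 5 enters in the last step.

The three steps most likely to fail, in order of risk:

Step 2 carries the highest risk. Oxygen transfer may go to C4 and give an ortho-quinone, 4 may dimerise by Diels–Alder reaction, and the ee is expected to be only about 60–80% by analogy with 2-alkylphenols, so 7 would be recrystallised and checked by chiral HPLC. The fallback sets out from 3 and comes back to the route at 7, and brings the oxygen in after the coumarin is made, as an epoxide. 3 and 5 are condensed with Et3N in MeCN (the known benzofuranone–salicylaldehyde coumarin synthesis) to 3-[2,5-dihydroxy-4-(3-methylbut-2-en-1-yl)phenyl]-7-methoxy-2H-chromen-2-one F2. Ag2O in Et2O oxidises this to the quinone 2-(7-methoxy-2-oxo-2H-chromen-3-yl)-5-(3-methylbut-2-en-1-yl)cyclohexa-2,5-diene-1,4-dione F3. Asymmetric nucleophilic epoxidation of the prenyl-bearing double bond (tBuOOH, N-(9-anthracenylmethyl)cinchonidinium or -cinchoninium chloride, whichever leads to the (1S,6R)-epoxide, toluene/aqueous K2CO3, −20 °C) gives 3-[(1S,6R)-6-(3-methylbut-2-en-1-yl)-2,5-dioxo-7-oxabicyclo[4.1.0]hept-3-en-3-yl]-7-methoxy-2H-chromen-2-one F4. PhSeSePh/NaBH4/AcOH in EtOH at 0 °C then opens the epoxide by attack of phenylselenide at the secondary carbon followed by deselenation, which leaves the tertiary C–O bond and gives 7. Site-selectivity between the two quinone double bonds in the epoxidation has to be checked.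

Step 3 is next. Acyl transfer may be outrun by amine addition to the dienone, by dehydration to the quinone, or by an α-ketol shift. The fallback sets out from 3 and 5 and comes back at 7, and makes the C=C bond before dearomatisation. 5 is silylated (TBSCl, imidazole, DMF) to 2-{[tert-butyl(dimethyl)silyl]oxy}-4-methoxybenzaldehyde F5. Knoevenagel condensation with 3 (Et3N, 4 Å molecular sieves, toluene, 60 °C) gives (3E)-3-(2-{[tert-butyl(dimethyl)silyl]oxy}-4-methoxybenzylidene)-5-hydroxy-6-(3-methylbut-2-en-1-yl)-1-benzofuran-2(3H)-one F6, whose capped phenol cannot translactonise. The iodane dearomatisation of step 2 (reagent enantiomer chosen for 6R) then gives (3E,6R)-3-(2-{[tert-butyl(dimethyl)silyl]oxy}-4-methoxybenzylidene)-6-hydroxy-6-(3-methylbut-2-en-1-yl)-1-benzofuran-2,5(3H,6H)-dione F7. Buffered fluoride (Bu4NF, AcOH, THF, 0 °C) frees the phenoxide, whose quinone-methide resonance lets the arylidene bond rotate. The phenoxide opens the enol lactone, closing the pyranone ring and releasing the ring ketone, to give 7 with no base-mediated C–C bond formation on the dearomatised ring.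

Step 1 is third. Prenylation may go to C4 instead of C6, the product may cyclise to a chroman, or a second prenyl group may add. The fallback sets out from 1 and comes back at 3. NBS in MeCN at 0 °C brominates 1 ortho to the hydroxyl at the open C6 position to give 6-bromo-5-hydroxy-1-benzofuran-2(3H)-one F1. A base-free Stille coupling with tributyl(3-methylbut-2-en-1-yl)stannane (Pd(PPh3)4, LiCl, DMF, 80 °C) then puts the prenyl group on that carbon and gives 3.

**Further compounds**

F1 | step 1 | 6-bromo-5-hydroxy-1-benzofuran-2(3H)-one | O=C1Cc2cc(O)c(Br)cc2O1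
F2 | step 2 | 3-[2,5-dihydroxy-4-(3-methylbut-2-en-1-yl)phenyl]-7-methoxy-2H-chromen-2-one | COc1ccc2cc(-c3cc(O)c(CC=C(C)C)cc3O)c(=O)oc2c1
F3 | step 2 | 2-(7-methoxy-2-oxo-2H-chromen-3-yl)-5-(3-methylbut-2-en-1-yl)cyclohexa-2,5-diene-1,4-dione | COc1ccc2cc(C3=CC(=O)C(CC=C(C)C)=CC3=O)c(=O)oc2c1
F4 | step 2 | 3-[(1S,6R)-6-(3-methylbut-2-en-1-yl)-2,5-dioxo-7-oxabicyclo[4.1.0]hept-3-en-3-yl]-7-methoxy-2H-chromen-2-one | COc1ccc2cc(C3=CC(=O)[C@]4(CC=C(C)C)O[C@@H]4C3=O)c(=O)oc2c1
F5 | step 3 | 2-{[tert-butyl(dimethyl)silyl]oxy}-4-methoxybenzaldehyde | COc1ccc(C=O)c(O[Si](C)(C)C(C)(C)C)c1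
F6 | step 3 | (3E)-3-(2-{[tert-butyl(dimethyl)silyl]oxy}-4-methoxybenzylidene)-5-hydroxy-6-(3-methylbut-2-en-1-yl)-1-benzofuran-2(3H)-one | O=C1Oc2cc(CC=C(C)C)c(O)cc2/C1=C\c1ccc(OC)cc1O[Si](C)(C)C(C)(C)C
F7 | step 3 | (3E,6R)-3-(2-{[tert-butyl(dimethyl)silyl]oxy}-4-methoxybenzylidene)-6-hydroxy-6-(3-methylbut-2-en-1-yl)-1-benzofuran-2,5(3H,6H)-dione | O=C1OC2=C[C@](O)(CC=C(C)C)C(=O)C=C2/C1=C\c1ccc(OC)cc1O[Si](C)(C)C(C)(C)C
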